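**Retrosynthetic overview**

1. The last C–C bond joins the ketone carbon to C1' of ring A. It comes from the Weinreb amide of an (R)-2-silyloxy-3-arylpropanoic acid and the 4-lithio derivative of 2-prenylresorcinol bis(methoxymethyl) ether; ring A is taken from resorcinol and is not built.
2. Ring B is the only ring that is constructed: its phenol is the dehydrogenation product of a 2-prenyl-4-alkylcyclohex-2-enone.
3. That cyclohexenone is opened by a Robinson disconnection (ring bonds C1–C6 and C2=C3) into an (R)-2-silyloxy-5-oxopentanoate, made from D-glutamic acid, and 7-methylocta-1,6-dien-3-one, made from 6-methylhept-5-en-2-one.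
4. Feature used: in ring B the hydroxyl carbon C4, the prenyl-bearing carbon C3 beside it and the chain-bearing carbon C1 para to it are the carbonyl, α- and γ-carbons of a cyclohex-2-enone. The CH2–CH(OH)–C(=O) unit with the single (R) stereocentre is C3–C2–C1 of (R)-2-hydroxyglutaric acid.
5. Order: ring B is closed in step 8 and aromatised in steps 9–10; ring A is attached in step 15.

Key step: step 8

Assumption: diazotisation of D-glutamic acid is taken to run with overall retention, as is general for α-amino acids with a free carboxylate, so C2 of D-glutamic acid becomes the (R)-carbinol carbon of the target without any inversion step.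

**Route**

Step 1
Reactants: 1 D-glutamic acid
Product: 2 (R)-5-oxotetrahydrofuran-2-carboxylic acid
Conditions: NaNO2, 2 M aq. HCl, 0 °C → rt
Reagents that add atoms: none
Why: Diazotisation gives a diazonium ion that is displaced first by the α-carboxylate (α-lactone, inversion) and then by the γ-carboxylate (second inversion), so the γ-lactone should form with net retention and C2 is R (deaminative lactonisation with neighbouring-group participation).

Step 2
Reactants: 2 (R)-5-oxotetrahydrofuran-2-carboxylic acid
Product: 3 tert-butyl (R)-5-oxotetrahydrofuran-2-carboxylate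
Conditions: Cl3CC(=NH)OtBu, BF3·OEt2 (cat.), CH2Cl2–cyclohexane, rt
Reagents that add atoms: tert-butyl 2,2,2-trichloroacetimidate, CC(C)(C)OC(=N)C(Cl)(Cl)Cl
Why: Acid-catalysed O-alkylation of the carboxylic acid by the trichloroacetimidate (tert-butyl transfer) gives the hindered ester that should later resist the aluminium amide and iBu2AlH, with lactone and stereocentre not involved.

Step 3
Reactants: 3 tert-butyl (R)-5-oxotetrahydrofuran-2-carboxylate
Product: 4 tert-butyl (R)-2-hydroxy-5-[methoxy(methyl)amino]-5-oxopentanoate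
Conditions: MeNH(OMe)·HCl, AlMe3, CH2Cl2, 0 °C → rt; aq. potassium sodium tartrate; used crude at once
Reagents that add atoms: N,O-dimethylhydroxylamine hydrochloride, CNOC.Cl
Why: Aminolysis by the aluminium amide formed from AlMe3 and the amine salt (Weinreb amidation of a lactone) opens the unhindered γ-lactone carbonyl while the tert-butyl ester is too hindered to react, and the C2–O bond is not broken, so configuration is kept.

Step 4
Reactants: 4 tert-butyl (R)-2-hydroxy-5-[methoxy(methyl)amino]-5-oxopentanoate
Product: 5 tert-butyl (R)-2-[(tert-butyldimethylsilyl)oxy]-5-[methoxy(methyl)amino]-5-oxopentanoate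
Conditions: TBSCl, imidazole, DMF, rt
Reagents that add atoms: tert-butyldimethylsilyl chloride, CC(C)(C)[Si](C)(C)Cl
Why: Imidazole-promoted silylation of the secondary alcohol (silyl ether formation) blocks relactonisation and protects the carbinol for the rest of the route.

Step 5
Reactants: 5 tert-butyl (R)-2-[(tert-butyldimethylsilyl)oxy]-5-[methoxy(methyl)amino]-5-oxopentanoate
Product: 6 tert-butyl (R)-2-[(tert-butyldimethylsilyl)oxy]-5-oxopentanoate
Conditions: iBu2AlH (1.2 equiv), THF, −78 °C; aq. potassium sodium tartrate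
Reagents that add atoms: none
Why: The hydride adds once to the N-methoxy-N-methylamide and the aluminium-chelated hemiaminal survives until work-up (Weinreb amide reduction), so the aldehyde should form without over-reduction while the tert-butyl ester is untouched at −78 °C.

Step 6
Reactants: 7 6-methylhept-5-en-2-one
Product: 9 1-(dimethylamino)-7-methyloct-6-en-3-one, via lithium enolate 8 (not isolated)
Conditions: LiN(iPr)2, THF, −78 °C; CH2=NMe2+ I−, −78 °C → rt
Reagents that add atoms: N,N-dimethylmethyleneiminium iodide (Eschenmoser's salt), C=[N+](C)C.[I-]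
Why: Kinetic deprotonation by the hindered amide base takes a methyl proton and the terminal enolate is aminomethylated by the preformed iminium salt (Mannich reaction of a preformed enolate), which places the new carbon on the methyl side as required.

Step 7
Reactants: 9 1-(dimethylamino)-7-methyloct-6-en-3-one
Product: 11 7-methylocta-1,6-dien-3-one, via methiodide 10 (not isolated)
Conditions: MeI, CH2Cl2, rt; then sat. aq. NaHCO3, rt; used at once
Reagents that add atoms: none
Why: N-Methylation turns the amine into a leaving group and mild base effects E1cB loss of trimethylamine from the β-ammonio ketone (Mannich-base methiodide route to vinyl ketones), leaving the remote trisubstituted alkene alone.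

Step 8
Reactants: 6 tert-butyl (R)-2-[(tert-butyldimethylsilyl)oxy]-5-oxopentanoate; 11 7-methylocta-1,6-dien-3-one
Product: 14 tert-butyl (2R)-2-[(tert-butyldimethylsilyl)oxy]-3-[3-(3-methylbut-2-en-1-yl)-4-oxocyclohex-2-en-1-yl]propanoate, via pyrrolidine enamine 12 (not isolated), via keto aldehyde 13 (not isolated)
Conditions: pyrrolidine (0.3 equiv), AcOH (0.3 equiv), 11 (1.5 equiv), MeCN, 6 added slowly, 0 °C → rt; then 50 °C
Reagents that add atoms: none
Why: Pyrrolidine condenses with 6 to enamine 12, whose nucleophilic carbon (future ring carbon C1) adds to the unsubstituted terminus of 11 (future C6), and hydrolysis of the iminium gives keto aldehyde 13; this is the amine-mediated Michael addition of an aldehyde to a vinyl ketone followed by aldol condensation, the Robinson annulation variant used for 4-substituted cyclohex-2-enones. The ketone α′-methylene that already carries the prenyl CH2 then attacks the aldehyde (activated as its iminium) in a 6-(enolendo)-exo-trig closure, and loss of water gives the conjugated enone with C2=C3. The only new stereocentre, ring carbon C1, is uncontrolled and 14 should form as an epimer mixture, which is acceptable because this carbon becomes sp2 in step 10; the (R)-silyloxy ester centre is not enolised by the buffered amine. The step needs the cross-Michael addition to beat self-aldol of 6, which slow addition of 6 to an excess of the unhindered, highly electrophilic vinyl ketone should secure, and it needs closure through the α′-carbon, which is the only enolisable position that can reach the aldehyde in a six-membered ring (the others would give four-membered rings).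

Step 9
Reactants: 14 tert-butyl (2R)-2-[(tert-butyldimethylsilyl)oxy]-3-[3-(3-methylbut-2-en-1-yl)-4-oxocyclohex-2-en-1-yl]propanoate
Product: 16 tert-butyl (2R)-2-[(tert-butyldimethylsilyl)oxy]-3-[3-(3-methylbut-2-en-1-yl)-4-(trimethylsilyloxy)cyclohexa-2,4-dien-1-yl]propanoate, via lithium dienolate 15 (not isolated)
Conditions: LiN(iPr)2 (1.05 equiv), THF, −78 °C; TMSCl, −78 → 0 °C; used crude
Reagents that add atoms: chlorotrimethylsilane, C[Si](C)(C)Cl
Why: Kinetic deprotonation at the α′-methylene C5 of the enone, which is far more acidic than the ester α-hydrogen so the silyloxy stereocentre is not touched, followed by O-silylation gives the cross-conjugated silyl dienol ether (kinetic silyl enol ether formation).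

Step 10
Reactants: 16 tert-butyl (2R)-2-[(tert-butyldimethylsilyl)oxy]-3-[3-(3-methylbut-2-en-1-yl)-4-(trimethylsilyloxy)cyclohexa-2,4-dien-1-yl]propanoate
Product: 18 tert-butyl (2R)-2-[(tert-butyldimethylsilyl)oxy]-3-[4-hydroxy-3-(3-methylbut-2-en-1-yl)phenyl]propanoate, via cyclohexadienone 17 (not isolated)
Conditions: Pd(OAc)2 (1.05 equiv), MeCN, rt
Reagents that add atoms: none
Why: Saegusa–Ito oxidation, in which divalent palladium is transferred to C5 of the enol ether and β-hydride elimination introduces C5=C6, gives the cross-conjugated dienone 17 with a hydrogen on its sp3 ring carbon, which tautomerises to the phenol with prenyl ortho and the chain para to oxygen.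

Step 11
Reactants: 18 tert-butyl (2R)-2-[(tert-butyldimethylsilyl)oxy]-3-[4-hydroxy-3-(3-methylbut-2-en-1-yl)phenyl]propanoate
Product: 20 (2R)-2-[(tert-butyldimethylsilyl)oxy]-3-[4-hydroxy-3-(3-methylbut-2-en-1-yl)phenyl]propanoic acid, via bis(trimethylsilyl) derivative 19 (not isolated)
Conditions: TMSOTf (3.5 equiv), 2,6-lutidine (5 equiv), CH2Cl2, 0 °C → rt; aq. citric acid work-up
Reagents that add atoms: none
Why: Silyl triflate-mediated cleavage of the tert-butyl ester (O-silylation, loss of the tert-butyl group as isobutene to the buffering base) gives the trimethylsilyl ester and aryl trimethylsilyl ether, both hydrolysed on mild work-up, under conditions that should spare the secondary TBS ether and the ortho-prenylphenol, which would not tolerate CF3CO2H.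

Step 12
Reactants: 20 (2R)-2-[(tert-butyldimethylsilyl)oxy]-3-[4-hydroxy-3-(3-methylbut-2-en-1-yl)phenyl]propanoic acid
Product: 21 (2R)-2-[(tert-butyldimethylsilyl)oxy]-3-[4-hydroxy-3-(3-methylbut-2-en-1-yl)phenyl]-N-methoxy-N-methylpropanamide
Conditions: MeNH(OMe)·HCl, EDC·HCl, HOBt, iPr2NEt, CH2Cl2, 0 °C → rt
Reagents that add atoms: N,O-dimethylhydroxylamine hydrochloride, CNOC.Cl
Why: Carbodiimide coupling through the HOBt ester (amide bond formation) should favour the amine over the hindered phenol as nucleophile, and an α-silyloxy acid has no azlactone pathway for epimerisation.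

Step 13
Reactants: 22 resorcinol
Product: 23 1,3-bis(methoxymethoxy)benzene
Conditions: MOMCl, iPr2NEt, CH2Cl2, 0 °C → rt
Reagents that add atoms: chloromethyl methyl ether, COCCl
Why: O-Alkylation of both phenols by the α-chloro ether (Williamson-type etherification) installs the MOM groups that direct both later lithiations and are removed by acid at the end.

Step 14
Reactants: 23 1,3-bis(methoxymethoxy)benzene; 24 1-bromo-3-methylbut-2-ene (prenyl bromide)
Product: 26 1,3-bis(methoxymethoxy)-2-(3-methylbut-2-en-1-yl)benzene, via 2-lithio arene 25 (not isolated)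
Conditions: n-BuLi, THF, 0 °C → rt; then 24, −78 °C → rt
Reagents that add atoms: none
Why: Directed ortho-metalation at C2, the position flanked by both OMOM groups, followed by SN2 alkylation of the aryllithium by the primary allylic bromide should give the 2-prenyl compound.

Step 15
Reactants: 26 1,3-bis(methoxymethoxy)-2-(3-methylbut-2-en-1-yl)benzene; 21 (2R)-2-[(tert-butyldimethylsilyl)oxy]-3-[4-hydroxy-3-(3-methylbut-2-en-1-yl)phenyl]-N-methoxy-N-methylpropanamide
Product: 28 (2R)-1-[2,4-bis(methoxymethoxy)-3-(3-methylbut-2-en-1-yl)phenyl]-2-[(tert-butyldimethylsilyl)oxy]-3-[4-hydroxy-3-(3-methylbut-2-en-1-yl)phenyl]propan-1-one, via aryllithium 27 (not isolated)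
Conditions: 26 (3.0 equiv), n-BuLi (2.8 equiv), TMEDA, THF, −20 → 0 °C; then 21 (1 equiv), −78 → −20 °C; sat. aq. NH4Cl
Reagents that add atoms: none
Why: With C2 blocked, directed ortho-metalation occurs at C4 next to an OMOM group, and the aryllithium acylates the Weinreb amide through a chelated tetrahedral intermediate that collapses only on quench (Weinreb ketone synthesis), so no over-addition occurs and no enolisable ketone meets base; one equivalent of 27 is consumed by the phenol of 21 and returns 26.

Step 16
Reactants: 28 (2R)-1-[2,4-bis(methoxymethoxy)-3-(3-methylbut-2-en-1-yl)phenyl]-2-[(tert-butyldimethylsilyl)oxy]-3-[4-hydroxy-3-(3-methylbut-2-en-1-yl)phenyl]propan-1-one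
Product: 29 Glycybridin C, (2R)-1-[2,4-dihydroxy-3-(3-methylbut-2-en-1-yl)phenyl]-2-hydroxy-3-[4-hydroxy-3-(3-methylbut-2-en-1-yl)phenyl]propan-1-one
Conditions: 3 M aq. HCl, MeOH, rt → 40 °C
Reagents that add atoms: none
Why: Acid-catalysed acetal cleavage removes both MOM ethers and the same medium solvolyses the secondary TBS ether (global acidic deprotection), and at this mild acidity the prenyl groups should not cyclise onto the neighbouring phenols nor the α-hydroxy ketone enolise, so the R centre from step 1 is delivered unchanged.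

**Compound list**

1 | D-glutamic acid | N[C@H](CCC(=O)O)C(=O)O | starting material
2 | (R)-5-oxotetrahydrofuran-2-carboxylic acid | O=C(O)[C@H]1CCC(=O)O1 | intermediate
3 | tert-butyl (R)-5-oxotetrahydrofuran-2-carboxylate | CC(C)(C)OC(=O)[C@H]1CCC(=O)O1 | intermediate
4 | tert-butyl (R)-2-hydroxy-5-[methoxy(methyl)amino]-5-oxopentanoate | CON(C)C(=O)CC[C@@H](O)C(=O)OC(C)(C)C | intermediate
5 | tert-butyl (R)-2-[(tert-butyldimethylsilyl)oxy]-5-[methoxy(methyl)amino]-5-oxopentanoate | CON(C)C(=O)CC[C@@H](O[Si](C)(C)C(C)(C)C)C(=O)OC(C)(C)C | intermediate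
6 | tert-butyl (R)-2-[(tert-butyldimethylsilyl)oxy]-5-oxopentanoate | O=CCC[C@@H](O[Si](C)(C)C(C)(C)C)C(=O)OC(C)(C)C | intermediate
7 | 6-methylhept-5-en-2-one | CC(=O)CCC=C(C)C | starting material
8 | lithium 6-methylhepta-1,5-dien-2-olate (kinetic enolate of 7) | C=C(O[Li])CCC=C(C)C | intermediate
9 | 1-(dimethylamino)-7-methyloct-6-en-3-one | CN(C)CCC(=O)CCC=C(C)C | intermediate
10 | trimethyl(7-methyl-3-oxooct-6-en-1-yl)ammonium iodide | C[N+](C)(C)CCC(=O)CCC=C(C)C.[I-] | intermediate
11 | 7-methylocta-1,6-dien-3-one | C=CC(=O)CCC=C(C)C | intermediate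
12 | tert-butyl (2R,4E)-2-[(tert-butyldimethylsilyl)oxy]-5-(pyrrolidin-1-yl)pent-4-enoate | C1CCN(C1)/C=C/C[C@@H](O[Si](C)(C)C(C)(C)C)C(=O)OC(C)(C)C | intermediate
13 | tert-butyl (2R)-2-[(tert-butyldimethylsilyl)oxy]-4-formyl-11-methyl-7-oxododec-10-enoate (both C4 epimers) | O=CC(CCC(=O)CCC=C(C)C)C[C@@H](O[Si](C)(C)C(C)(C)C)C(=O)OC(C)(C)C | intermediate
14 | tert-butyl (2R)-2-[(tert-butyldimethylsilyl)oxy]-3-[3-(3-methylbut-2-en-1-yl)-4-oxocyclohex-2-en-1-yl]propanoate (both epimers at ring C1) | O=C1CCC(C[C@@H](O[Si](C)(C)C(C)(C)C)C(=O)OC(C)(C)C)C=C1CC=C(C)C | intermediate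
15 | lithium cross-conjugated dienolate of 14 (O–C=C at the former α′-carbon C5; side chain 2R) | [Li]OC1=CCC(C[C@@H](O[Si](C)(C)C(C)(C)C)C(=O)OC(C)(C)C)C=C1CC=C(C)C | intermediate
16 | tert-butyl (2R)-2-[(tert-butyldimethylsilyl)oxy]-3-[3-(3-methylbut-2-en-1-yl)-4-(trimethylsilyloxy)cyclohexa-2,4-dien-1-yl]propanoate | C[Si](C)(C)OC1=CCC(C[C@@H](O[Si](C)(C)C(C)(C)C)C(=O)OC(C)(C)C)C=C1CC=C(C)C | intermediate
17 | tert-butyl (2R)-2-[(tert-butyldimethylsilyl)oxy]-3-[3-(3-methylbut-2-en-1-yl)-4-oxocyclohexa-2,5-dien-1-yl]propanoate | O=C1C=CC(C[C@@H](O[Si](C)(C)C(C)(C)C)C(=O)OC(C)(C)C)C=C1CC=C(C)C | intermediate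
18 | tert-butyl (2R)-2-[(tert-butyldimethylsilyl)oxy]-3-[4-hydroxy-3-(3-methylbut-2-en-1-yl)phenyl]propanoate | CC(C)=CCc1cc(C[C@@H](O[Si](C)(C)C(C)(C)C)C(=O)OC(C)(C)C)ccc1O | intermediate
19 | trimethylsilyl (2R)-2-[(tert-butyldimethylsilyl)oxy]-3-[3-(3-methylbut-2-en-1-yl)-4-(trimethylsilyloxy)phenyl]propanoate | CC(C)=CCc1cc(C[C@@H](O[Si](C)(C)C(C)(C)C)C(=O)O[Si](C)(C)C)ccc1O[Si](C)(C)C | intermediate
20 | (2R)-2-[(tert-butyldimethylsilyl)oxy]-3-[4-hydroxy-3-(3-methylbut-2-en-1-yl)phenyl]propanoic acid | CC(C)=CCc1cc(C[C@@H](O[Si](C)(C)C(C)(C)C)C(=O)O)ccc1O | intermediate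
21 | (2R)-2-[(tert-butyldimethylsilyl)oxy]-3-[4-hydroxy-3-(3-methylbut-2-en-1-yl)phenyl]-N-methoxy-N-methylpropanamide | CC(C)=CCc1cc(C[C@@H](O[Si](C)(C)C(C)(C)C)C(=O)N(C)OC)ccc1O | intermediate
22 | resorcinol | Oc1cccc(O)c1 | starting material
23 | 1,3-bis(methoxymethoxy)benzene | COCOc1cccc(OCOC)c1 | intermediate
24 | 1-bromo-3-methylbut-2-ene (prenyl bromide) | CC(C)=CCBr | starting material
25 | 2-lithio-1,3-bis(methoxymethoxy)benzene | [Li]c1c(OCOC)cccc1OCOC | intermediate
26 | 1,3-bis(methoxymethoxy)-2-(3-methylbut-2-en-1-yl)benzene | COCOc1cccc(OCOC)c1CC=C(C)C | intermediate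
27 | 4-lithio-1,3-bis(methoxymethoxy)-2-(3-methylbut-2-en-1-yl)benzene | [Li]c1ccc(OCOC)c(CC=C(C)C)c1OCOC | intermediate
28 | (2R)-1-[2,4-bis(methoxymethoxy)-3-(3-methylbut-2-en-1-yl)phenyl]-2-[(tert-butyldimethylsilyl)oxy]-3-[4-hydroxy-3-(3-methylbut-2-en-1-yl)phenyl]propan-1-one | CC(C)=CCc1cc(C[C@@H](O[Si](C)(C)C(C)(C)C)C(=O)c2ccc(OCOC)c(CC=C(C)C)c2OCOC)ccc1O | intermediate
29 | Glycybridin C, (2R)-1-[2,4-dihydroxy-3-(3-methylbut-2-en-1-yl)phenyl]-2-hydroxy-3-[4-hydroxy-3-(3-methylbut-2-en-1-yl)phenyl]propan-1-one | CC(C)=CCc1cc(C[C@@H](O)C(=O)c2ccc(O)c(CC=C(C)C)c2O)ccc1O | target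

**Step count and risks**

Total step count: 16. Longest linear sequence: 12 steps (1–5, 8–12, 15, 16).

Steps most likely to fail:

Step 8. Self-aldol condensation of 6 and oligomerisation of 11 may outrun the cross-Michael addition, or the sequence may stop at the open keto aldehyde. The fallback sets out from 6 and returns at 14. Aldehyde 6 is converted with TMSCl, Et3N and NaI in MeCN into its trimethylsilyl enol ether, tert-butyl (2R)-2-[(tert-butyldimethylsilyl)oxy]-5-(trimethylsilyloxy)pent-4-enoate F1, which carries no free aldehyde and cannot self-condense. A Mukaiyama–Michael addition of F1 to 11 (TiCl4, CH2Cl2, −78 °C) should give keto aldehyde 13, now isolated. A separate aldol condensation (pyrrolidine, AcOH, toluene, 50 °C) then closes it to 14.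

Step 10. The divalent palladium may be diverted to the prenyl alkene, or, once the phenol has formed, may effect oxypalladation of the ortho-prenylphenol with ring closure to a chromene; adventitious acid may also protodesilylate 16 back to 14. The fallback sets out from 14 and returns at 18. Lithium dienolate 15 is trapped with PhSeCl at −78 °C to give the α′-selenide, tert-butyl (2R)-2-[(tert-butyldimethylsilyl)oxy]-3-[3-(3-methylbut-2-en-1-yl)-4-oxo-5-(phenylselanyl)cyclohex-2-en-1-yl]propanoate F2. Oxidation with H2O2 and pyridine (CH2Cl2, 0 °C → rt) and syn-elimination of the selenoxide should give dienone 17, which tautomerises to 18 without any transition metal.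

Step 15. n-BuLi may remove a proton from the benzylic–allylic CH2 of the prenyl group, which sits between two coordinating OMOM groups, instead of from ring C4, so that the wrong carbanion meets the Weinreb amide. The fallback sets out from 23 and returns at 28. Bromination of 23 with NBS (MeCN, 0 °C) gives 1-bromo-2,4-bis(methoxymethoxy)benzene F3. Deprotonation between the two OMOM groups with lithium 2,2,6,6-tetramethylpiperidide (THF, −78 °C) and alkylation with 24 gives 1-bromo-2,4-bis(methoxymethoxy)-3-(3-methylbut-2-en-1-yl)benzene F4. Bromine–lithium exchange on F4 (n-BuLi, THF, −78 °C) then generates 27 regiospecifically, at a temperature where proton transfer should not occur, and addition to 21 as in step 15 gives 28.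

**Further compounds**

F1 | step 8 | tert-butyl (2R)-2-[(tert-butyldimethylsilyl)oxy]-5-(trimethylsilyloxy)pent-4-enoate | C[Si](C)(C)OC=CC[C@@H](O[Si](C)(C)C(C)(C)C)C(=O)OC(C)(C)C
F2 | step 10 | tert-butyl (2R)-2-[(tert-butyldimethylsilyl)oxy]-3-[3-(3-methylbut-2-en-1-yl)-4-oxo-5-(phenylselanyl)cyclohex-2-en-1-yl]propanoate | O=C1C([Se]c2ccccc2)CC(C[C@@H](O[Si](C)(C)C(C)(C)C)C(=O)OC(C)(C)C)C=C1CC=C(C)C
F3 | step 15 | 1-bromo-2,4-bis(methoxymethoxy)benzene | COCOc1ccc(Br)c(OCOC)c1
F4 | step 15 | 1-bromo-2,4-bis(methoxymethoxy)-3-(3-methylbut-2-en-1-yl)benzene | COCOc1ccc(Br)c(OCOC)c1CC=C(C)C
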